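## The problem

CNP0080516.0 is a dihydrochalcone. A 3-arylpropanoyl chain links ring B, a 4-hydroxy-3-prenylphenyl group, to C6 of ring A, which is a 5,7-dihydroxy-2,2-dimethylchroman (chroman numbering O1, C2–C4, C4a, C5–C8, C8a is used throughout).

The molecule has no stereocentre, so nothing has to be set and nothing can direct anything else. The difficulties are regiochemistry and functional-group tolerance.

Ring A is a phloroglucinol with one of its three oxygens tied into the pyran. That oxygen must be the one para to the acyl carbon (O1 para to C6). Closing a pyran onto a prenylated acylphloroglucinol can use either neighbouring oxygen and so can give the 6-acyl or the 8-acyl chroman.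

The ortho-prenylphenol of ring B is the fragile part. Acid can cyclise it to a second chroman, and hydrogenation, electrophilic halogen and strong Lewis acids attack its alkene. The electron-rich ring A also makes any benzylic alcohol on the way easy to ionise. The ketone sits between two hydroxyls, is hindered and chelated, and is best brought in as a carbon already attached to C6.

The feature that opens the structure is the unit O1–C8a=C4a–C5 of ring A. It is the cyclic enol ether of a β-keto acid whose methyl group is C8. Adding C6 and C7 as a malonate residue at the C5 carbonyl gives a precursor in which O1 is already para to the future C6 carboxyl carbon, so closing C7–C8 can give only one arene.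

Remark on the chemistry: compounds 3 and 13 are racemic; both stereocentres are erased later (steps 2 and 11), so no enantiocontrol is needed.

## Retrosynthesis

**17 to 16.** The last disconnection removes two methoxymethyl (MOM) acetals from O5 and O7. Both sit ortho to the ketone, so the released phenols become hydrogen-bonded and the acetals should cleave under mild acid. The ring B phenol is carried free, so no harsher deprotection is needed next to the prenyl group. The forward step must use acid weak enough to spare the ortho-prenylphenol.

**16 to 13 and 15.** The bond between ring B and the benzylic CH2 of the chain is cut, and the ketone is traced back to a secondary allylic alcohol. Forward, this is a Heck arylation of allylic alcohol 13 by aryl iodide 15 that delivers the saturated ketone directly. Two neighbouring cuts were weighed: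
- Friedel–Crafts acylation of a 5,7-dioxygenated chroman would reopen the C6/C8 question and expose the prenyl group to Lewis acid.
- An aldol route through the chalcone would need the enone C=C reduced in the presence of the prenyl alkene.

The Heck cut gives two fragments of similar size. It asks for β-hydride elimination toward the carbinol C–H and for tolerance of a free phenol and a trisubstituted alkene.

**13 to 9 via 12, 11 and 10.** The vinyl–carbinol bond is cut (a vinyl Grignard addition to aldehyde 12). The aldehyde is traced through benzylic alcohol 11 and bis-MOM ester 10 to dihydroxy ester 9. The carboxyl carbon of 9 thus becomes the ketone carbon of the target. Direct addition of a vinyl metal to the ester would over-add, and amide formation from a doubly ortho-substituted benzoate is unattractive, so the reduction–oxidation detour is accepted. The forward steps must handle the acid-labile, electron-rich benzylic alcohols 11 and 13 without acid.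

**9 to 8.** The C7–C8 bond is cut and ring A is opened to acylmalonate 8. The classical neighbour cuts the pyran instead (O1–C2 and C4–C4a) and has to choose between two oxygens on ring closure. In 8 the ring oxygen and the carbon skeleton are already joined in a dihydropyran, so regiochemistry is fixed by connectivity. The precursor is monocyclic with a symmetrical diester. The forward reaction must deprotonate the C6 methyl group in the presence of the acidic malonate methine, and C-cyclisation must beat deacylation.

**8 to 5 and 6.** The bond between the ketone carbon and the malonate carbon is cut. Forward, acid 5 is activated as acid chloride 7 and C-acylates the magnesium enolate of dimethyl malonate 6. This is the shortest way to attach C6 and C7 with both at the carboxyl oxidation level.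

**5 to 1 and 2 via 4 and 3.** After ester hydrolysis (5 from 4), the O1–C2 bond is cut, which is an acid-mediated addition of the ketone enol oxygen to the prenyl alkene of 3. Then the C4–C4a bond is cut, which is C-prenylation of ethyl acetoacetate 1 with prenyl bromide 2. The whole pyran with its geminal methyl groups and the C8 methyl group come from two bulk chemicals.

**15 to 14 and 2.** The aryl–CH2 bond of the ring B prenyl group is cut. Forward, the sodium phenoxide of 4-iodophenol 14 is C-alkylated ortho by prenyl bromide 2. The para position is blocked by iodine. Iodinating a pre-formed prenylphenol is avoided because the alkene would react with the electrophilic halogen.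

## Roads not taken

**Alternative 1:** Aryne insertion into a carboxylic acid.
- Cut: the C6–C(=O) bond together with the C7–O (or C5–O) bond of ring A, giving a chroman aryne and the ring B propanoic acid.
- Forward key step: fluoride removes silicon from 2,2-dimethyl-6-(trimethylsilyl)chroman-5,7-diyl bis(trifluoromethanesulfonate) A3 and expels one triflate. The carboxylate of 3-[4-acetoxy-3-(3-methylbut-2-en-1-yl)phenyl]propanoic acid A4 adds with oxygen at C7 (or C5). The aryl anion at C6 attacks the ester carbonyl and the four-membered intermediate opens to ortho-hydroxyaryl ketone A1, formed with its 5-hydroxy-7-triflyloxy isomer A2. Hydrolysis of the remaining triflate and the acetate would take both isomers to the target.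
- Merits: very convergent. The ketone and its neighbouring hydroxyl appear in one operation, the two regioisomers converge, and no acid comes near the prenyl group.
- Weak points: A3 needs silicon at C6 and not C8 of a 5,7-dioxygenated chroman, which is the same C6/C8 problem moved to an earlier stage. The aryl anion at C6 sits ortho to the second triflate, so loss of that triflate to a second aryne or sulfonyl migration competes with acyl transfer. Simple protonation gives only the aryl ester.
- Comparison: this endgame is clearly shorter, since the chosen plan spends five steps turning the ester carbon of 9 into the ketone. The chosen plan offers in return regiochemistry settled by construction and steps of established scope.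

**Alternative 2:** Propargyl ether Claisen cascade.
- Cut: C4–C4a and O1–C2 of the pyran, on the complete dihydrochalcone.
- Forward key step: heating 1-{2,6-dihydroxy-4-[(2-methylbut-3-yn-2-yl)oxy]phenyl}-3-[4-hydroxy-3-(3-methylbut-2-en-1-yl)phenyl]propan-1-one A6 triggers a [3,3] shift to an allenyl dienone, a 1,5-hydrogen shift and an oxa-6π electrocyclisation to 2H-chromene A5. The C3=C4 bond must then be hydrogenated.
- Merits: the ether sits on the one non-chelated oxygen para to the acyl group and its two ortho carbons are equivalent, so pyran regiochemistry is fixed by symmetry. The route is very short.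
- Weak points: the final reduction must distinguish a cis-disubstituted styrene-type alkene from the trisubstituted prenyl alkene. Selectivity with RhCl(PPh3)3 or diimide is plausible, but under- and over-reduced material would differ from the target by two hydrogens only. A6 also requires an acylphloroglucinol that already carries ring B, which means an aromatic acylation in the presence of an ortho-prenylphenol.
- Comparison: this route is shorter, probably by half. The chosen plan offers in return a pyran that is saturated from the first steps and a ring B that never meets hydrogen or a Lewis acid.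

**Alternative 3:** ortho-Quinone methide and isobutene.
- Cut: C4–C3 and O1–C2, a [4+2] between an ortho-quinone methide of ring A and isobutene A9.
- Forward key step: Mannich base 1-[3-(dimethylaminomethyl)-4-hydroxy-2,6-bis(methoxymethoxy)phenyl]-3-[4-(methoxymethoxy)-3-(3-methylbut-2-en-1-yl)phenyl]propan-1-one A8 loses its amine on heating. The quinone methide adds A9 with oxygen bonding to the tertiary carbon, giving the tris(methoxymethyl) ether of the target, A7.
- Merits: the pyran with both methyl groups forms in one step from a C4 feedstock. The aminomethyl group enters ortho to the only free hydroxyl, whose two ortho positions are equivalent, so regiochemistry is again fixed by symmetry. Both aryl rings are already joined.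
- Weak points: the quinone methide is generated hot in a molecule that carries its own electron-rich trisubstituted alkene. Capture by the prenyl group of a second molecule competes unless A9 is used in large excess under pressure. The final deprotection must also remove a MOM group on ring B that is not activated by a carbonyl, which needs stronger acid right beside the prenylphenol it liberates.
- Comparison: this route is at least as convergent and probably no longer. The chosen plan offers in return no competition between two alkenes, no pressure step, and a last step that removes only ortho-carbonyl acetals.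

Key step: step 5

Step 1
Reactants: 1 ethyl acetoacetate; 2 prenyl bromide (1-bromo-3-methylbut-2-ene)
Product: 3 ethyl 2-acetyl-5-methylhex-4-enoate (racemic)
Conditions: K2CO3, acetone, reflux (1 in excess)
Reagents that add atoms: none
Why: Acetoacetic ester alkylation; the soft enolate is C-alkylated by the primary allylic bromide and an excess of 1 limits dialkylation. The C2 stereocentre is racemic and disappears on enolisation in step 2.

Step 2
Reactants: 3 ethyl 2-acetyl-5-methylhex-4-enoate
Product: 4 ethyl 2,2,6-trimethyl-3,4-dihydro-2H-pyran-5-carboxylate
Conditions: TfOH (5 mol%), CH2Cl2, 0 °C to rt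
Reagents that add atoms: none
Why: Acid-catalysed intramolecular Markovnikov hydroalkoxylation, as known for 2-prenyl 1,3-dicarbonyl compounds; the tertiary cation from the trisubstituted alkene is captured by the ketone enol oxygen in a 6-endo-trig closure. The product is a stabilised vinylogous carbonate, so the equilibrium lies on its side.

Step 3
Reactants: 4 ethyl 2,2,6-trimethyl-3,4-dihydro-2H-pyran-5-carboxylate
Product: 5 2,2,6-trimethyl-3,4-dihydro-2H-pyran-5-carboxylic acid
Conditions: NaOH, EtOH–H2O, reflux; then cold 1 M HCl to pH 3
Reagents that add atoms: sodium hydroxide, [Na+].[OH-]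
Why: Saponification of a vinylogous carbonate ester, which needs heat but leaves the base-stable enol ether intact; 6-methyl-dihydropyran-5-carboxylic acids of this type are stable, isolable acids. Cold, brief acidification avoids hydrolysis of the enol ether.

Step 4
Reactants: 5 2,2,6-trimethyl-3,4-dihydro-2H-pyran-5-carboxylic acid; 6 dimethyl malonate
Product: 8 dimethyl 2-[(2,2,6-trimethyl-3,4-dihydro-2H-pyran-5-yl)carbonyl]propanedioate, via 2,2,6-trimethyl-3,4-dihydro-2H-pyran-5-carbonyl chloride 7 (not isolated)
Conditions: (COCl)2, cat. DMF, CH2Cl2, 0 °C to rt, evaporate; then 6, MgCl2, Et3N, MeCN, 0 °C to rt; cold dilute HCl work-up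
Reagents that add atoms: none
Why: Acid chloride formation followed by C-acylation of the chelated magnesium enolate of the malonate (MgCl2/Et3N soft enolisation), which gives C- rather than O-acylation because the product is trapped as its magnesium chelate. Acid chlorides of 6-methyl-dihydropyran-5-carboxylic acids are known acylating agents.

Step 5
Reactants: 8 dimethyl 2-[(2,2,6-trimethyl-3,4-dihydro-2H-pyran-5-yl)carbonyl]propanedioate
Product: 9 methyl 5,7-dihydroxy-2,2-dimethylchroman-6-carboxylate
Conditions: LiN(iPr)2 (3.5 equiv), THF, −78 °C to rt; then cold aq. HCl
Reagents that add atoms: none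
Why: The first equivalent of LiN(iPr)2 removes the methine proton of 8 and a second removes a proton of the C6 methyl group of the dihydropyran, which is γ to the ketone through the enol ether double bond, so a dienolate with its charge on the ketone oxygen forms beside the malonate carbanion. Its CH2 terminus adds to one ester carbonyl (new C7–C8 bond), methoxide leaves, and loss of a proton from C8 turns the cyclohexenedione into the lithium diphenoxide of 9, which the acid quench sets free. The closest known reaction type is the intramolecular Claisen (Dieckmann-type) condensation of polycarbonyl polyanions to acylphloroglucinols and phloroglucinol carboxylates, combined with γ-deprotonation of β-alkoxy enoates and enones; the stronger amide base is chosen because the methyl group of the monoanion is far less acidic than that of a neutral vinylogous ester. Ring A closes in a 6-(enolendo)-exo-trig mode, since C8 and C8a of the dienolate both become ring atoms while the ester C=O is exocyclic. No stereocentre is formed. The step needs C-cyclisation to win over deacylation of the acylmalonate; a hindered non-nucleophilic base, the anionic and therefore cleavage-resistant tricarbonyl unit and the irreversible aromatisation should secure this. Regiochemistry is not a matter of selectivity: the two esters are equivalent, the methyl group is the only other acidic site and O1 is already bonded to C8a, so only the arene with the carboxyl carbon between two hydroxyls and para to O1 can result.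

Step 6
Reactants: 9 methyl 5,7-dihydroxy-2,2-dimethylchroman-6-carboxylate
Product: 10 methyl 5,7-bis(methoxymethoxy)-2,2-dimethylchroman-6-carboxylate
Conditions: NaH, MOMCl, DMF, 0 °C to rt
Reagents that add atoms: chloromethyl methyl ether (MOMCl), COCCl
Why: Williamson-type O-alkylation of both phenoxides; full deprotonation with NaH in DMF breaks the hydrogen bonds to the ester that would slow alkylation under amine-base conditions, and the hard electrophile reacts at oxygen rather than at C8.

Step 7
Reactants: 10 methyl 5,7-bis(methoxymethoxy)-2,2-dimethylchroman-6-carboxylate
Product: 11 [5,7-bis(methoxymethoxy)-2,2-dimethylchroman-6-yl]methanol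
Conditions: LiAlH4, THF, 0 °C to rt; aq. NaOH work-up
Reagents that add atoms: none
Why: Hydride reduction of the hindered benzoate to the benzylic alcohol; MOM ethers are inert to hydride. The basic work-up and use of the crude product protect the easily ionised, electron-rich benzylic alcohol.

Step 8
Reactants: 11 [5,7-bis(methoxymethoxy)-2,2-dimethylchroman-6-yl]methanol
Product: 12 5,7-bis(methoxymethoxy)-2,2-dimethylchroman-6-carbaldehyde
Conditions: MnO2, CH2Cl2, rt
Reagents that add atoms: none
Why: Selective oxidation of a benzylic alcohol under neutral, heterogeneous conditions; electron-rich benzylic alcohols react fast and over-oxidation does not occur.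

Step 9
Reactants: 12 5,7-bis(methoxymethoxy)-2,2-dimethylchroman-6-carbaldehyde
Product: 13 1-[5,7-bis(methoxymethoxy)-2,2-dimethylchroman-6-yl]prop-2-en-1-ol (racemic)
Conditions: CH2=CHMgBr, THF, −78 to 0 °C; sat. aq. NH4Cl
Reagents that add atoms: vinylmagnesium bromide, C=C[Mg]Br
Why: Grignard 1,2-addition to the aldehyde, helped by chelation to the flanking acetal oxygens. The new carbinol centre is racemic and becomes the ketone carbon in step 11; the acid-labile alcohol is purified on base-deactivated silica or used crude.

Step 10
Reactants: 14 4-iodophenol; 2 prenyl bromide
Product: 15 4-iodo-2-(3-methylbut-2-en-1-yl)phenol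
Conditions: NaH, toluene, 0 °C; then 2, rt to 60 °C
Reagents that add atoms: none
Why: ortho-C-Alkylation of a sodium phenoxide in a non-polar medium; the tight ion pair shields oxygen and directs the allylic halide to the ortho carbon, and the para position is blocked by iodine. The iodide is in place beforehand, so no electrophilic halogenation has to be done next to the alkene.

Step 11
Reactants: 13 1-[5,7-bis(methoxymethoxy)-2,2-dimethylchroman-6-yl]prop-2-en-1-ol; 15 4-iodo-2-(3-methylbut-2-en-1-yl)phenol
Product: 16 1-[5,7-bis(methoxymethoxy)-2,2-dimethylchroman-6-yl]-3-[4-hydroxy-3-(3-methylbut-2-en-1-yl)phenyl]propan-1-one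
Conditions: Pd(OAc)2 (5 mol%), Bu4NCl, NaHCO3, DMF, 50 °C
Reagents that add atoms: none
Why: Heck arylation of a secondary allylic alcohol under ligand-free phase-transfer conditions; zerovalent palladium inserts into the C–I bond, the aryl group adds to the terminal alkene carbon and β-hydride elimination toward the carbinol C–H gives the enol and hence the saturated ketone. The prenyl alkene is trisubstituted and meta to iodine, so it neither inserts nor cyclises, and the free phenol is tolerated by the weak base.

Step 12
Reactants: 16 1-[5,7-bis(methoxymethoxy)-2,2-dimethylchroman-6-yl]-3-[4-hydroxy-3-(3-methylbut-2-en-1-yl)phenyl]propan-1-one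
Product: 17 1-(5,7-dihydroxy-2,2-dimethylchroman-6-yl)-3-[4-hydroxy-3-(3-methylbut-2-en-1-yl)phenyl]propan-1-one (CNP0080516.0)
Conditions: 3 M aq. HCl, MeOH, rt
Reagents that add atoms: none
Why: Acid-catalysed acetal cleavage; both MOM groups are ortho to the ketone and their loss is assisted by hydrogen bonding of the emerging phenols to the carbonyl group, so dilute acid at room temperature should suffice. Such conditions are commonly used in the presence of prenyl groups.

## Compound list

1 | ethyl acetoacetate | CCOC(=O)CC(C)=O | starting material
2 | prenyl bromide (1-bromo-3-methylbut-2-ene) | CC(C)=CCBr | starting material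
3 | ethyl 2-acetyl-5-methylhex-4-enoate (racemic) | CCOC(=O)C(CC=C(C)C)C(C)=O | intermediate
4 | ethyl 2,2,6-trimethyl-3,4-dihydro-2H-pyran-5-carboxylate | CCOC(=O)C1=C(C)OC(C)(C)CC1 | intermediate
5 | 2,2,6-trimethyl-3,4-dihydro-2H-pyran-5-carboxylic acid | OC(=O)C1=C(C)OC(C)(C)CC1 | intermediate
6 | dimethyl malonate | COC(=O)CC(=O)OC | starting material
7 | 2,2,6-trimethyl-3,4-dihydro-2H-pyran-5-carbonyl chloride | ClC(=O)C1=C(C)OC(C)(C)CC1 | intermediate (not isolated)
8 | dimethyl 2-[(2,2,6-trimethyl-3,4-dihydro-2H-pyran-5-yl)carbonyl]propanedioate | COC(=O)C(C(=O)OC)C(=O)C1=C(C)OC(C)(C)CC1 | intermediate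
9 | methyl 5,7-dihydroxy-2,2-dimethylchroman-6-carboxylate | COC(=O)c1c(O)cc2OC(C)(C)CCc2c1O | intermediate
10 | methyl 5,7-bis(methoxymethoxy)-2,2-dimethylchroman-6-carboxylate | COCOc1cc2OC(C)(C)CCc2c(OCOC)c1C(=O)OC | intermediate
11 | [5,7-bis(methoxymethoxy)-2,2-dimethylchroman-6-yl]methanol | COCOc1cc2OC(C)(C)CCc2c(OCOC)c1CO | intermediate
12 | 5,7-bis(methoxymethoxy)-2,2-dimethylchroman-6-carbaldehyde | COCOc1cc2OC(C)(C)CCc2c(OCOC)c1C=O | intermediate
13 | 1-[5,7-bis(methoxymethoxy)-2,2-dimethylchroman-6-yl]prop-2-en-1-ol (racemic) | COCOc1cc2OC(C)(C)CCc2c(OCOC)c1C(O)C=C | intermediate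
14 | 4-iodophenol | Oc1ccc(I)cc1 | starting material
15 | 4-iodo-2-(3-methylbut-2-en-1-yl)phenol | CC(C)=CCc1cc(I)ccc1O | intermediate
16 | 1-[5,7-bis(methoxymethoxy)-2,2-dimethylchroman-6-yl]-3-[4-hydroxy-3-(3-methylbut-2-en-1-yl)phenyl]propan-1-one | CC(C)=CCc1cc(CCC(=O)c2c(OCOC)cc3OC(C)(C)CCc3c2OCOC)ccc1O | intermediate
17 | 1-(5,7-dihydroxy-2,2-dimethylchroman-6-yl)-3-[4-hydroxy-3-(3-methylbut-2-en-1-yl)phenyl]propan-1-one (CNP0080516.0) | CC(C)=CCc1cc(CCC(=O)c2c(O)cc3c(c2O)CCC(C)(C)O3)ccc1O | target

## Step count and least certain steps

Total step count: 12. Longest linear sequence: 11 (steps 1–9, 11, 12); step 10 makes the ring B fragment in one step from commercial material.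

**Step 5 (key step).**
- What may go wrong: the second deprotonation or the ring closure stalls. Both ester groups belong to the delocalised malonate anion and are poor electrophiles, so the acylmalonate could be recovered or slowly deacylated on warming.
- Fallback: it sets out from prenyl bromide 2 and returns at 9. Commercial methyl 2,4,6-trihydroxybenzoate F1 would be C-prenylated with 2 (aq. KOH, 0 °C to rt) to methyl 2,4,6-trihydroxy-3-(3-methylbut-2-en-1-yl)benzoate F2. Acid (p-TsOH, toluene, 80 °C) would then close the pyran through the hydroxyl para to the ester, the only one not hydrogen-bonded to the carbonyl group, to give 9. The price is that regiocontrol by connectivity is lost: closure through the ortho hydroxyl competes and would have to be suppressed or its product separated.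

**Step 10.**
- What may go wrong: O-alkylation and double alkylation outrun ortho-C-alkylation of the phenoxide, because the selectivity rests only on ion pairing in a non-polar solvent.
- Fallback: it sets out from 14 and returns at 15. O-Allylation (allyl bromide, K2CO3, acetone) would give 1-iodo-4-(prop-2-en-1-yloxy)benzene F3. Aromatic Claisen rearrangement (N,N-diethylaniline, 190 °C) would give 4-iodo-2-(prop-2-en-1-yl)phenol F4 with the allyl group necessarily ortho. Cross-metathesis with 2-methylbut-2-ene (second-generation Grubbs catalyst, RuCl2(=CHPh)(H2IMes)(PCy3), CH2Cl2, 40 °C) would convert allyl into prenyl and give 15.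

**Step 11.**
- What may go wrong: β-hydride elimination toward the benzylic CH2 instead of the carbinol C–H gives the arylated allylic alcohol instead of the ketone. The doubly ortho-oxygenated benzylic allylic alcohol may also ionise on heating.
- Fallback: it sets out from 13 and returns at 16. Oxidation with MnO2 (CH2Cl2, rt) would give 1-[5,7-bis(methoxymethoxy)-2,2-dimethylchroman-6-yl]prop-2-en-1-one F5, used at once. A reductive Heck reaction (conjugate hydroarylation) with 15 (Pd(OAc)2, HCO2Na, Bu4NCl, DMF, 40 °C) would give 16. Formate reduces the palladium enolate, so no choice between β-hydrogens arises.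

**Step 12.**
- What may go wrong: before both acetals are gone, acid protonates the prenyl alkene and the neighbouring ring B hydroxyl traps the tertiary cation, closing a second chroman.
- Fallback: it sets out from 16 and returns at 17. The ring B phenol would be masked with pivaloyl chloride and pyridine to give 4-{3-[5,7-bis(methoxymethoxy)-2,2-dimethylchroman-6-yl]-3-oxopropyl}-2-(3-methylbut-2-en-1-yl)phenyl 2,2-dimethylpropanoate F6. The acetals would be cleaved as in step 12 to 4-[3-(5,7-dihydroxy-2,2-dimethylchroman-6-yl)-3-oxopropyl]-2-(3-methylbut-2-en-1-yl)phenyl 2,2-dimethylpropanoate F7, in which the acylated oxygen can no longer act as the internal trap. The ester would then be removed with K2CO3 in MeOH at rt to give 17.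

## Further compounds

F1 | step 5 | methyl 2,4,6-trihydroxybenzoate | COC(=O)c1c(O)cc(O)cc1O
F2 | step 5 | methyl 2,4,6-trihydroxy-3-(3-methylbut-2-en-1-yl)benzoate | COC(=O)c1c(O)cc(O)c(CC=C(C)C)c1O
F3 | step 10 | 1-iodo-4-(prop-2-en-1-yloxy)benzene | C=CCOc1ccc(I)cc1
F4 | step 10 | 4-iodo-2-(prop-2-en-1-yl)phenol | C=CCc1cc(I)ccc1O
F5 | step 11 | 1-[5,7-bis(methoxymethoxy)-2,2-dimethylchroman-6-yl]prop-2-en-1-one | COCOc1cc2OC(C)(C)CCc2c(OCOC)c1C(=O)C=C
F6 | step 12 | 4-{3-[5,7-bis(methoxymethoxy)-2,2-dimethylchroman-6-yl]-3-oxopropyl}-2-(3-methylbut-2-en-1-yl)phenyl 2,2-dimethylpropanoate | CC(C)=CCc1cc(CCC(=O)c2c(OCOC)cc3OC(C)(C)CCc3c2OCOC)ccc1OC(=O)C(C)(C)C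
F7 | step 12 | 4-[3-(5,7-dihydroxy-2,2-dimethylchroman-6-yl)-3-oxopropyl]-2-(3-methylbut-2-en-1-yl)phenyl 2,2-dimethylpropanoate | CC(C)=CCc1cc(CCC(=O)c2c(O)cc3OC(C)(C)CCc3c2O)ccc1OC(=O)C(C)(C)C
A1 | alternative 1 | 4-{3-[7-hydroxy-2,2-dimethyl-5-(trifluoromethanesulfonyloxy)chroman-6-yl]-3-oxopropyl}-2-(3-methylbut-2-en-1-yl)phenyl acetate | CC(C)=CCc1cc(CCC(=O)c2c(O)cc3c(c2OS(=O)(=O)C(F)(F)F)CCC(C)(C)O3)ccc1OC(C)=O
A2 | alternative 1 | 4-{3-[5-hydroxy-2,2-dimethyl-7-(trifluoromethanesulfonyloxy)chroman-6-yl]-3-oxopropyl}-2-(3-methylbut-2-en-1-yl)phenyl acetate | CC(C)=CCc1cc(CCC(=O)c2c(OS(=O)(=O)C(F)(F)F)cc3c(c2O)CCC(C)(C)O3)ccc1OC(C)=O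
A3 | alternative 1 | 2,2-dimethyl-6-(trimethylsilyl)chroman-5,7-diyl bis(trifluoromethanesulfonate) | C[Si](C)(C)c1c(OS(=O)(=O)C(F)(F)F)cc2OC(C)(C)CCc2c1OS(=O)(=O)C(F)(F)F
A4 | alternative 1 | 3-[4-acetoxy-3-(3-methylbut-2-en-1-yl)phenyl]propanoic acid | CC(=O)Oc1ccc(CCC(=O)O)cc1CC=C(C)C
A5 | alternative 2 | 1-(5,7-dihydroxy-2,2-dimethyl-2H-chromen-6-yl)-3-[4-hydroxy-3-(3-methylbut-2-en-1-yl)phenyl]propan-1-one | CC(C)=CCc1cc(CCC(=O)c2c(O)cc3c(c2O)C=CC(C)(C)O3)ccc1O
A6 | alternative 2 | 1-{2,6-dihydroxy-4-[(2-methylbut-3-yn-2-yl)oxy]phenyl}-3-[4-hydroxy-3-(3-methylbut-2-en-1-yl)phenyl]propan-1-one | CC(C)=CCc1cc(CCC(=O)c2c(O)cc(OC(C)(C)C#C)cc2O)ccc1O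
A7 | alternative 3 | 1-[5,7-bis(methoxymethoxy)-2,2-dimethylchroman-6-yl]-3-[4-(methoxymethoxy)-3-(3-methylbut-2-en-1-yl)phenyl]propan-1-one | CC(C)=CCc1cc(CCC(=O)c2c(OCOC)cc3c(c2OCOC)CCC(C)(C)O3)ccc1OCOC
A8 | alternative 3 | 1-[3-(dimethylaminomethyl)-4-hydroxy-2,6-bis(methoxymethoxy)phenyl]-3-[4-(methoxymethoxy)-3-(3-methylbut-2-en-1-yl)phenyl]propan-1-one | CC(C)=CCc1cc(CCC(=O)c2c(OCOC)cc(O)c(CN(C)C)c2OCOC)ccc1OCOC
A9 | alternative 3 | isobutene (2-methylpropene) | CC(C)=C
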